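You expect an order of one, as many rounds as there is catalyst, and at the start free catalyst does go into starting material faster than into resting dimer, by a factor of 2.2 with the dimer's forward step counted alone; but the dimer's hold on the charge has to be reckoned.

starting material 0.25 M; free catalyst 5 mol%

    free catalyst + free catalyst ⇌ resting dimer (K1 = 45 /M, k1 = 37 /M/h)
    catalyst intermediate B → free catalyst + product (k2 = 5.1 /h)
    catalyst intermediate A ⇌ catalyst intermediate B (K3 = 17, k3 = 2.5 /h)
    starting material + free catalyst → catalyst intermediate A (k4 = 8.2 /M/h)

- apparent order in free catalyst when 20% of the starting material are converted (percent change of the rate of making product for one percent more free catalyst charged)

**What is left.** At 20% conversion, 0.200 M of starting material remains. Holding intermediates A and B steady at that level, the forms in the working round add up to 2.00 times the free catalyst. The dimer's back step has a half-life of 0.843 h, shorter than the 0.219 d this conversion takes, so I put the dimer at balance with free catalyst. Each dimer holds two of the charge, so the balance constant counts double, 90.0 /M, and the charge of 0.0125 M then leaves 0.00509 M of free catalyst.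

**The rule.** I carry the dimer share, the part of the catalyst charge held in resting dimer, the off-cycle form: 18.7%. With starting material held at this level, the rate follows free catalyst. One percent more free catalyst adds one percent to the forms in the round but two percent to the dimer, so the charge must grow by one percent plus the dimer share. The order is therefore one over one plus the share, 0.843.

**The check.** The forecast gives 0.86, between 0.78 and 0.95, with the dimer “holding only about a fifth of the charge”, a little above my figure. The simulation gives 0.86.

**The dimer's part.** Read backward, the rule turns this order into a dimer share of 15.9%, under my 18.7%. The dimer accounts for a part of how this flask answers to its charge. In a run of this flask without the back step of resting dimer to free catalyst, the rate at this conversion falls to 0.462 of the actual one. With no dimer share the rule gives an order of one, and a second flask, the same but with the dimer step taken away both ways, stands at 1.0.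

(The rate constants are assumed; no experiment stands behind them.)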